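At late times the readings of the two earlier runs, dusk and dawn, showed no trend beyond their scatter, so I began there when I was asked about a new flask of substrate under held gas.

| setting | dusk | dawn | flask |
|---|---|---|---|
| substrate | 0.28 M | 0.44 M | 0.20 M |
| gas | 27 mM (held) | 27 mM (held) | 27 mM (held) |
| remark | run made earlier | run made earlier |  |
| time |  |  | 5.0 d |

- dusk (time / d: target / %): 0.833: 68; 2.00: 89; 4.00: 87; 6.00: 86
- dawn (time / d: target / %): 0.833: 65; 2.00: 84; 4.00: 87; 6.00: 89

(each reading ± 2 percentage points)

- at the start none of the gas is in solution
- partner is what gas becomes in solution

* amount of target at 5.0 d, in percent of the substrate charged
* concentration of partner in solution at 5.0 d, in percent of saturation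

From 2.00 d on, the readings of both runs averaged 87.0% of the charge. At 0.833 d target stood at 68% in dusk and 65% in dawn, a gap of 3 percentage points against a scatter of 2 points on each reading, so these readings did not tell the two charges apart. My bench rule was to freeze what is nearly constant: with partner held at saturation, substrate falls first order whatever its charge (pseudo-first-order). From the mean early reading of 66.5% I read 0.399 d, my frozen-partner half-life, the time in which the part of the plateau still unreached halves.

The rule normally wants a reagent in excess, but saturation holds just 13.5% of the flask's charge, so the freeze stands on gas crossing as fast as partner is used. At a fixed half-life the demand for partner grows with the charge, and the flask carries 45.5% of the dawn charge, so I trusted the rule here. The time asked is 12.5 half-lives, so I expected target at the plateau and partner back at its saturation of 27 mM.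

The forecast gave 87% of target and 99% of saturation for partner, holding that “the reaction is finished”.

The flask gave 87.3% of target and >99.9% of saturation, with 0% of its substrate left after those 12.5 half-lives.

    substrate + partner → target (k = 3.60 L mol⁻¹ h⁻¹)
    substrate + 2 partner → side product (k = 25.0 L² mol⁻² h⁻¹)
    gas ⇌ partner, rate k3*(csat - [partner]) (kL = 1.60 h⁻¹)

At 0.367 d in the flask, substrate passed into target 7.0 times as fast as into side product, a selectivity factor. That moment lies close to 0.384 d, the mid-point of the turnover into target, and at 5.00 d the flask held 87.3% of target beside 12.7% of side product.

For the same flask read at 30 h, the half-life gives 11.4% of substrate left and 77.1% of target. The computed flask has 6.3% left and 82.0% of target, further along than my reckoning.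

All runs were generated by integration for an exercise.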